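**Retrosynthetic overview**
1. The five benzyl ethers are removed last with BCl3. Before that, the C7–aryl bond of the E-benzylidene is cut by a Heck disconnection into an α-methylene lactone and O-benzyl-4-iodoguaiacol.
2. The plan rests on the lactone O1–C2(=O)–C3–C4–C5 with exocyclic C7 on C3. C4 (resorcinol ring B) and C5 (catechol ring C) form an anti β-aryl homoallylic alcohol unit, and C3 carries both the carboxyl carbon C2 and C7. This is the pattern left by a 2-alkoxycarbonyl allylboronate adding to the ring C aldehyde.
3. Key disconnections are C4–C5 and O1–C2: the ring B (Z)-2-(borylmethyl)cinnamate plus 3,4-bis(benzyloxy)benzaldehyde under a chiral BINOL phosphoric acid. The lactone is the only ring built, and both stereocentres arise in that step.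
4. The boronate is traced back to 3,5-bis(benzyloxy)benzaldehyde by Corey–Fuchs homologation to the arylpropiolate, then syn hydroalumination and alkylation with the iodomethyl boronic ester.

Key step: step 4

Assumption: (R)-TRIP, that is (R)-3,3'-bis(2,4,6-triisopropylphenyl)-1,1'-binaphthyl-2,2'-diyl hydrogen phosphate, is taken to direct attack to the Re face of the aryl aldehyde as it does with simple allyl and (E)-crotyl pinacol boronates, which corresponds to (5R) here; if the ester-bearing boronate responds in the opposite sense, the (S)-catalyst would be used with no other change.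

**Route**

Step 1
Reactants: 1 3,5-bis(benzyloxy)benzaldehyde
Product: 2 1,3-bis(benzyloxy)-5-(2,2-dibromoethenyl)benzene
Conditions: CBr4 (2 equiv), PPh3 (4 equiv), CH2Cl2, 0 °C
Reagents that add atoms: carbon tetrabromide, BrC(Br)(Br)Br
Why: Ramirez dibromo-olefination (first half of the Corey–Fuchs homologation), in which the ylide Ph3P=CBr2 formed from CBr4 and PPh3 reacts with the aryl aldehyde in a Wittig reaction that the benzyl ethers do not disturb; no stereocentre is formed.

Step 2
Reactants: 2 1,3-bis(benzyloxy)-5-(2,2-dibromoethenyl)benzene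
Product: 4 methyl 3-[3,5-bis(benzyloxy)phenyl]prop-2-ynoate, via lithium arylacetylide 3 (not isolated)
Conditions: n-BuLi (2.2 equiv), THF, −78 °C; then ClCO2Me, −78 °C → rt
Reagents that add atoms: methyl chloroformate, COC(=O)Cl
Why: Second half of the Corey–Fuchs homologation, in which two equivalents of n-BuLi convert the dibromoalkene by elimination and bromine–lithium exchange into lithium acetylide 3, which is C-acylated by the chloroformate at a temperature where the aryl benzyl ethers are not metalated; no stereocentre is formed.

Step 3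
Reactants: 4 methyl 3-[3,5-bis(benzyloxy)phenyl]prop-2-ynoate; 5 2-(iodomethyl)-4,4,5,5-tetramethyl-1,3,2-dioxaborolane
Product: 7 methyl (Z)-3-[3,5-bis(benzyloxy)phenyl]-2-[(4,4,5,5-tetramethyl-1,3,2-dioxaborolan-2-yl)methyl]prop-2-enoate, via vinylalane 6 (not isolated)
Conditions: i-Bu2AlH (1.3 equiv), HMPA (2 equiv), THF, 0 °C; then 5 (1.5 equiv), 0 °C → rt
Reagents that add atoms: none
Why: Conjugate syn hydroalumination of the alkynoate by the i-Bu2AlH–HMPA complex (hydride to the β-carbon and aluminium to the α-carbon on the same side) should give α-alumino acrylate 6 with ring B cis to the ester, and alkylation of its C–Al bond by the iodomethyl boronic ester with retention should give the Z alkene with CH2B trans to ring B, a one-flask sequence established for 3-substituted 2-alkoxycarbonyl allylboronates.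

Step 4
Reactants: 7 methyl (Z)-3-[3,5-bis(benzyloxy)phenyl]-2-[(4,4,5,5-tetramethyl-1,3,2-dioxaborolan-2-yl)methyl]prop-2-enoate; 8 3,4-bis(benzyloxy)benzaldehyde
Product: 10 (4R,5R)-4-[3,5-bis(benzyloxy)phenyl]-5-[3,4-bis(benzyloxy)phenyl]-3-methylideneoxolan-2-one, via homoallyl borate 9 (not isolated)
Conditions: (R)-TRIP (10 mol%), 4 Å MS, PhMe, rt; then p-TsOH·H2O (5 mol%), rt
Reagents that add atoms: none
Why: Proposed new method: the phosphoric acid is expected to hydrogen-bond to a dioxaborolane oxygen of 7 and so raise the Lewis acidity of boron, after which aldehyde 8 binds to boron and the aryl-bearing γ-carbon of the boronate (future C4) attacks the carbonyl carbon (future C5) through a closed six-membered chair transition state with allylic transposition, so that the former CH2B carbon becomes the exocyclic methylene C7 on C3. The closest known reactions are the chiral phosphoric acid-catalysed allyl- and crotylboration of aldehydes with pinacol boronates and the achiral Brønsted or Lewis acid-catalysed allylboration–lactonisation of 2-alkoxycarbonyl allylboronates; what is untested is their combination, a weak chiral acid acting on an ester-deactivated γ-aryl boronate. The lactone, the only ring made, closes by 5-exo-trig attack of the boron-bound C5 oxygen (O1) of borate 9 on the methyl ester carbon C2 with loss of MeOBpin, and the catalytic p-TsOH completes this acyl substitution if the borate reacts slowly. The relative configuration follows from the alkene geometry of 7: ring B is trans to CH2B and therefore equatorial in the chair, the aryl of 8 is equatorial as well, and the resulting anti adduct is the 4,5-trans lactone. The absolute configuration is set by the catalyst, whose 3,3'-aryl groups shield one face of the boron-bound aldehyde so that attack on its Re face gives (5R) and, through the chair, (4R). The step therefore needs γ-regioselectivity, anti diastereoselectivity and aldehyde face selectivity, secured respectively by the closed transition state, the geometric purity of 7 and the chiral phosphate.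

Step 5
Reactants: 11 4-iodo-2-methoxyphenol
Product: 12 1-(benzyloxy)-4-iodo-2-methoxybenzene
Conditions: BnBr, K2CO3, DMF, rt
Reagents that add atoms: benzyl bromide, BrCc1ccccc1
Why: Williamson etherification of the phenoxide with a benzylic bromide, so that the Heck partner carries the same protecting group as the rest of the molecule and no free phenol is present in the palladium step; no stereocentre is formed.

Step 6
Reactants: 10 (4R,5R)-4-[3,5-bis(benzyloxy)phenyl]-5-[3,4-bis(benzyloxy)phenyl]-3-methylideneoxolan-2-one; 12 1-(benzyloxy)-4-iodo-2-methoxybenzene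
Product: 13 (3E,4R,5R)-3-{[4-(benzyloxy)-3-methoxyphenyl]methylidene}-4-[3,5-bis(benzyloxy)phenyl]-5-[3,4-bis(benzyloxy)phenyl]oxolan-2-one
Conditions: Pd(OAc)2 (5 mol%), n-Bu4NCl, KOAc, DMF, 70 °C
Reagents that add atoms: none
Why: Mizoroki–Heck arylation under phosphine-free conditions, in which the arylpalladium iodide adds syn across the exocyclic C3=C7 bond with the aryl on the terminal carbon C7 and syn β-hydride elimination from the benzylic C7–H, the usual course for five-membered α-methylene lactones, should give the conjugated benzylidene with the aryl anti to the lactone carbonyl (E), while the weak acetate base should leave C4 and C5 untouched.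

Step 7
Reactants: 13 (3E,4R,5R)-3-{[4-(benzyloxy)-3-methoxyphenyl]methylidene}-4-[3,5-bis(benzyloxy)phenyl]-5-[3,4-bis(benzyloxy)phenyl]oxolan-2-one
Product: 14 (3E,4R,5R)-5-(3,4-dihydroxyphenyl)-4-(3,5-dihydroxyphenyl)-3-[(4-hydroxy-3-methoxyphenyl)methylidene]oxolan-2-one (CNP0205330.2)
Conditions: BCl3 (10 equiv), C6HMe5 (15 equiv), CH2Cl2, −78 °C; then MeOH
Reagents that add atoms: none
Why: Lewis acid debenzylation in which BCl3 cleaves the five aryl benzyl ethers at −78 °C and pentamethylbenzene traps the benzyl cations, conditions that should spare the aryl methyl ether, the lactone and the benzylidene double bond (hydrogenolysis would reduce the alkene and cleave the benzylic C5–O1 bond) and leave the two stereocentres as set in step 4.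

**Compound list**
1 | 3,5-bis(benzyloxy)benzaldehyde | O=Cc1cc(OCc2ccccc2)cc(OCc2ccccc2)c1 | starting material
2 | 1,3-bis(benzyloxy)-5-(2,2-dibromoethenyl)benzene | BrC(Br)=Cc1cc(OCc2ccccc2)cc(OCc2ccccc2)c1 | intermediate
3 | lithium [3,5-bis(benzyloxy)phenyl]acetylide | [Li]C#Cc1cc(OCc2ccccc2)cc(OCc2ccccc2)c1 | intermediate
4 | methyl 3-[3,5-bis(benzyloxy)phenyl]prop-2-ynoate | COC(=O)C#Cc1cc(OCc2ccccc2)cc(OCc2ccccc2)c1 | intermediate
5 | 2-(iodomethyl)-4,4,5,5-tetramethyl-1,3,2-dioxaborolane | CC1(C)OB(CI)OC1(C)C | starting material
6 | methyl (E)-3-[3,5-bis(benzyloxy)phenyl]-2-[bis(2-methylpropyl)alumanyl]prop-2-enoate (ring B cis to the ester) | COC(=O)/C([Al](CC(C)C)CC(C)C)=C\c1cc(OCc2ccccc2)cc(OCc2ccccc2)c1 | intermediate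
7 | methyl (Z)-3-[3,5-bis(benzyloxy)phenyl]-2-[(4,4,5,5-tetramethyl-1,3,2-dioxaborolan-2-yl)methyl]prop-2-enoate (ring B cis to the ester, trans to CH2B) | COC(=O)/C(CB1OC(C)(C)C(C)(C)O1)=C\c1cc(OCc2ccccc2)cc(OCc2ccccc2)c1 | intermediate
8 | 3,4-bis(benzyloxy)benzaldehyde | O=Cc1ccc(OCc2ccccc2)c(OCc2ccccc2)c1 | starting material
9 | methyl (3R,4R)-3-[3,5-bis(benzyloxy)phenyl]-4-[3,4-bis(benzyloxy)phenyl]-2-methylidene-4-[(4,4,5,5-tetramethyl-1,3,2-dioxaborolan-2-yl)oxy]butanoate | COC(=O)C(=C)[C@@H](c1cc(OCc2ccccc2)cc(OCc2ccccc2)c1)[C@H](c1ccc(OCc2ccccc2)c(OCc2ccccc2)c1)OB1OC(C)(C)C(C)(C)O1 | intermediate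
10 | (4R,5R)-4-[3,5-bis(benzyloxy)phenyl]-5-[3,4-bis(benzyloxy)phenyl]-3-methylideneoxolan-2-one (trans) | C=C1C(=O)O[C@@H](c2ccc(OCc3ccccc3)c(OCc3ccccc3)c2)[C@@H]1c1cc(OCc2ccccc2)cc(OCc2ccccc2)c1 | intermediate
11 | 4-iodo-2-methoxyphenol | COc1cc(I)ccc1O | starting material
12 | 1-(benzyloxy)-4-iodo-2-methoxybenzene | COc1cc(I)ccc1OCc1ccccc1 | intermediate
13 | (3E,4R,5R)-3-{[4-(benzyloxy)-3-methoxyphenyl]methylidene}-4-[3,5-bis(benzyloxy)phenyl]-5-[3,4-bis(benzyloxy)phenyl]oxolan-2-one | COc1cc(/C=C2/C(=O)O[C@@H](c3ccc(OCc4ccccc4)c(OCc4ccccc4)c3)[C@@H]2c2cc(OCc3ccccc3)cc(OCc3ccccc3)c2)ccc1OCc1ccccc1 | intermediate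
14 | (3E,4R,5R)-5-(3,4-dihydroxyphenyl)-4-(3,5-dihydroxyphenyl)-3-[(4-hydroxy-3-methoxyphenyl)methylidene]oxolan-2-one | COc1cc(/C=C2/C(=O)O[C@@H](c3ccc(O)c(O)c3)[C@@H]2c2cc(O)cc(O)c2)ccc1O | target

**Step count**
Total: 7 steps. Longest linear sequence: 6 steps (steps 1, 2, 3, 4, 6 and 7); step 5 is a one-step side branch.

**Steps most likely to fail**

Step 4. The weak chiral acid may not activate the ester-deactivated, γ-aryl boronate enough towards an electron-rich aldehyde, so conversion may be slow. Discrimination between the two aldehyde faces may also be poor, and ring closure of the borate may stall. The fallback sets out from 7 and 8 and uses the known achiral variant: catalytic CF3SO3H in toluene at 0 °C → rt, a Brønsted acid-catalysed allylboration–lactonisation established for this class of boronates and expected to give the trans lactone with electron-rich aryl aldehydes. This would give the racemate, that is 10 together with (4S,5S)-4-[3,5-bis(benzyloxy)phenyl]-5-[3,4-bis(benzyloxy)phenyl]-3-methylideneoxolan-2-one F1. The two enantiomers would then be separated by preparative chromatography on a chiral stationary phase, and the route is rejoined at 10.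

Step 6. β-Hydride elimination may go into the ring (towards C4–H), or the double bond may later migrate to the endocyclic butenolide through palladium hydride re-addition or γ-deprotonation. Either process would destroy the C4 stereocentre; incomplete E selectivity is a lesser concern. The fallback sets out from 10 and replaces the palladium chemistry by olefin cross-metathesis, which has no alkylpalladium intermediate. Commercial 4-(benzyloxy)-3-methoxybenzaldehyde would be methylenated by a Wittig reaction (Ph3PCH3Br, KOt-Bu, THF) to 1-(benzyloxy)-4-ethenyl-2-methoxybenzene F2. This styrene, in excess, would be coupled with 10 using the second-generation Hoveyda–Grubbs catalyst RuCl2(=CH-C6H4-2-O-i-Pr)(H2IMes) and 2,6-dichloro-1,4-benzoquinone as isomerisation suppressor in toluene at 80 °C, with loss of ethene. The thermodynamically preferred E alkene is expected, and the route is rejoined at 13.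

Step 3. Alkene geometry may be lost through the aluminium allenoate form of 6, the ester may undergo 1,2-reduction, or C-alkylation of the vinylalane may be sluggish. The fallback sets out from 4 and builds the same alkene by three stereoretentive steps. Syn hydrostannation catalysed by Pd(PPh3)4 (Bu3SnH, THF, rt) should place tin on the α-carbon and give methyl (E)-3-[3,5-bis(benzyloxy)phenyl]-2-(tributylstannyl)prop-2-enoate F3. Iododestannylation (I2, CH2Cl2, 0 °C) should give methyl (E)-3-[3,5-bis(benzyloxy)phenyl]-2-iodoprop-2-enoate F4. Negishi coupling catalysed by Pd(PPh3)4 with iodo[(4,4,5,5-tetramethyl-1,3,2-dioxaborolan-2-yl)methyl]zinc F5, made from 5 and Zn dust in THF, should then deliver the allylboronate, and the route is rejoined at 7.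

**Further compounds**
F1 | step 4 | (4S,5S)-4-[3,5-bis(benzyloxy)phenyl]-5-[3,4-bis(benzyloxy)phenyl]-3-methylideneoxolan-2-one | C=C1C(=O)O[C@H](c2ccc(OCc3ccccc3)c(OCc3ccccc3)c2)[C@H]1c1cc(OCc2ccccc2)cc(OCc2ccccc2)c1
F2 | step 6 | 1-(benzyloxy)-4-ethenyl-2-methoxybenzene | COc1cc(C=C)ccc1OCc1ccccc1
F3 | step 3 | methyl (E)-3-[3,5-bis(benzyloxy)phenyl]-2-(tributylstannyl)prop-2-enoate | COC(=O)/C([Sn](CCCC)(CCCC)CCCC)=C\c1cc(OCc2ccccc2)cc(OCc2ccccc2)c1
F4 | step 3 | methyl (E)-3-[3,5-bis(benzyloxy)phenyl]-2-iodoprop-2-enoate | COC(=O)/C(I)=C\c1cc(OCc2ccccc2)cc(OCc2ccccc2)c1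
F5 | step 3 | iodo[(4,4,5,5-tetramethyl-1,3,2-dioxaborolan-2-yl)methyl]zinc | CC1(C)OB(C[Zn]I)OC1(C)C
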